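The route rests on disconnecting the aryl ether bond O1–C8a in ring C of the middle flavan unit. C8a of the middle ring A is flanked by C8, which bears the upper unit, and by C4a, which bears C4. A fluorine on C8a therefore first directs the metalation at C8 that attaches the upper unit and then acts as leaving group. In the key step the C2 alkoxide of an open-chain 1,3-diol, which already holds all three flavan units and the C2 and C3 stereocentres, displaces this fluoride (intramolecular SNAr, 6-exo) and closes the last ring. Ionic hydrogenation of the tertiary C4 alcohol then sets the all-cis middle unit, and one hydrogenolysis removes fifteen benzyl groups.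

Key step: step 14

Remark: flavan numbering (O1, C2, C3, C4, C4a, C5 to C8, C8a) is used for every unit and for its open-chain precursors.
Assumption: the C4 carbinol centres of 12 to 15 and of 27 and 28 form as epimer mixtures; this is harmless because C4 is ionised in steps 8 and 15.

Step 1
Reactants: 1 (S)-4-benzyl-1,3-oxazolidin-2-one; 2 (benzyloxy)acetyl chloride
Product: 3 (S)-4-benzyl-3-[(benzyloxy)acetyl]-1,3-oxazolidin-2-one
Conditions: n-BuLi, THF, −78 °C; then 2, −78 → 0 °C
Reagents that add atoms: none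
Why: N-acylation of the lithiated oxazolidinone by the acid chloride is the standard entry to an Evans glycolate imide and forms no stereocentre.

Step 2
Reactants: 3 (S)-4-benzyl-3-[(benzyloxy)acetyl]-1,3-oxazolidin-2-one; 4 3,4,5-tris(benzyloxy)benzaldehyde
Product: 6 (4S)-4-benzyl-3-[(2S,3R)-2-(benzyloxy)-3-hydroxy-3-[3,4,5-tris(benzyloxy)phenyl]propanoyl]-1,3-oxazolidin-2-one (syn aldol adduct), via boron Z-enolate 5 (not isolated)
Conditions: Bu2BOTf, Et3N, CH2Cl2, −78 → 0 °C; then 4, −78 → 0 °C; H2O2, MeOH, pH 7 buffer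
Reagents that add atoms: none
Why: Evans syn-aldol reaction, in which the Z-boron enolate reacts through a closed Zimmerman–Traxler transition state on the face away from the auxiliary benzyl group, so the (2S,3R) syn pair that becomes C3 and C2 of both 5-deoxy flavan units should be set by the auxiliary.

Step 3
Reactants: 6 syn aldol adduct
Product: 7 (2S,3R)-2-(benzyloxy)-3-hydroxy-N-methoxy-N-methyl-3-[3,4,5-tris(benzyloxy)phenyl]propanamide (Weinreb amide)
Conditions: MeNH(OMe)·HCl, AlMe3, CH2Cl2, −20 → 0 °C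
Reagents that add atoms: N,O-dimethylhydroxylamine hydrochloride CNOC.Cl
Why: Aluminium amide transamination of the imide (Weinreb amide formation) is assisted by the free β-hydroxyl and should release the auxiliary without touching either stereocentre.

Step 4
Reactants: 8 4-bromo-3-fluorophenol
Product: 9 4-(benzyloxy)-1-bromo-2-fluorobenzene
Conditions: BnBr, K2CO3, DMF, rt
Reagents that add atoms: benzyl bromide BrCc1ccccc1
Why: Williamson ether synthesis on the phenol gives the arene that serves as ring A of both the upper and the middle unit.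

Step 5
Reactants: 9 4-(benzyloxy)-1-bromo-2-fluorobenzene; 7 Weinreb amide
Product: 11 (2S,3R)-2-(benzyloxy)-1-[4-(benzyloxy)-2-fluorophenyl]-3-hydroxy-3-[3,4,5-tris(benzyloxy)phenyl]propan-1-one, via aryllithium 10 (not isolated)
Conditions: 9, n-BuLi, THF, −78 °C; then 7 (pre-treated with t-BuMgCl, THF, −78 °C), −78 °C; aq NH4Cl
Reagents that add atoms: none
Why: Bromine–lithium exchange gives an ortho-fluoro aryllithium that is stable at −78 °C and adds once to the Weinreb amide (chelated tetrahedral intermediate), whose hydroxyl is masked as the magnesium alkoxide, so C2 and C3 are untouched.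

Step 6
Reactants: 11 upper-unit aryl ketone
Product: 12 (1RS,2S,3R)-2-(benzyloxy)-1-[4-(benzyloxy)-2-fluorophenyl]-3-[3,4,5-tris(benzyloxy)phenyl]propane-1,3-diol
Conditions: NaBH4, THF/MeOH, −20 °C
Reagents that add atoms: none
Why: Borohydride reduction removes the carbonyl that would make C3–H acidic under the basic ring closure, and the new C4 carbinol centre may form as either epimer because C4 is ionised in step 8.

Step 7
Reactants: 12 open-chain 1,3-diol of the upper unit
Product: 14 (2R,3S,4RS)-3,7-bis(benzyloxy)-2-[3,4,5-tris(benzyloxy)phenyl]chroman-4-yl acetate (2,3-cis flavan), via potassium flavan-4-olate 13 (not isolated)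
Conditions: KOt-Bu, 18-crown-6, THF, 60 °C; then Ac2O, 0 °C
Reagents that add atoms: acetic anhydride CC(=O)OC(C)=O
Why: Intramolecular SNAr in which the C2 alkoxide displaces the ortho fluoride in a 6-exo closure (the C4 alkoxide could only close a four-membered ring and O3 is benzylated), retention at C2 and C3 turning the syn relationship into the 2,3-cis flavan, after which the surviving C4 alkoxide is acetylated in the same flask.

Step 8
Reactants: 14 upper-unit flavan-4-yl acetate; 9 4-(benzyloxy)-1-bromo-2-fluorobenzene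
Product: 18 (2R,3R,4R)-3,7-bis(benzyloxy)-4-[6-(benzyloxy)-3-bromo-2-fluorophenyl]-2-[3,4,5-tris(benzyloxy)phenyl]chromane (2,3-cis-3,4-trans), via 4-bromoflavan 15 (not isolated), via aryllithium 16 (not isolated), via arylzinc bromide 17 (not isolated)
Conditions: 9, LiN(i-Pr)2, THF, −78 °C; ZnBr2, −78 → 0 °C; solvent exchange to toluene; separately 14, Me3SiBr, CH2Cl2, −40 °C; mix, −40 °C → rt
Reagents that add atoms: none
Why: Uncatalysed coupling of an arylzinc halide with a secondary benzylic bromide through a benzylic cation ion pair (the C7 benzyloxy group stabilises the C4 cation), in which deprotonation between F and OBn fixes the C4–C8 regiochemistry and aryl delivery anti to the pseudo-axial C3 benzyloxy group, as in Lewis acid interflavan couplings of 2,3-cis electrophiles, should give the 3,4-trans (4R) product.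

Step 9
Reactants: 18 upper flavan carrying the bromofluoroarene; 7 Weinreb amide
Product: 20 (2S,3R)-2-(benzyloxy)-1-{4-(benzyloxy)-3-[(2R,3R,4R)-3,7-bis(benzyloxy)-2-[3,4,5-tris(benzyloxy)phenyl]chroman-4-yl]-2-fluorophenyl}-3-hydroxy-3-[3,4,5-tris(benzyloxy)phenyl]propan-1-one, via aryllithium 19 (not isolated)
Conditions: 18, t-BuLi, THF, −78 °C; then 7 (pre-treated with t-BuMgCl, THF, −78 °C), −78 °C; aq NH4Cl
Reagents that add atoms: none
Why: Bromine–lithium exchange at −78 °C outruns deprotonation of the diarylmethine and loss of LiF, and the aryllithium acylates the Weinreb amide exactly as in step 5, which places the C2 and C3 stereocentres of the middle unit.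

Step 10
Reactants: 21 (−)-epicatechin
Product: 22 5,7,3′,4′-tetra-O-benzyl-(−)-epicatechin
Conditions: BnBr, K2CO3, DMF, 0 °C → rt
Reagents that add atoms: benzyl bromide BrCc1ccccc1
Why: Phenoxide O-alkylation with a weak base leaves the secondary alcohol and the C2 stereocentre untouched.

Step 11
Reactants: 22 5,7,3′,4′-tetra-O-benzyl-(−)-epicatechin
Product: 23 3,5,7,3′,4′-penta-O-benzyl-(−)-epicatechin
Conditions: NaH, BnBr, DMF, 0 °C → rt
Reagents that add atoms: benzyl bromide BrCc1ccccc1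
Why: Williamson etherification of the C3 alkoxide makes every protecting group in the route a benzyl ether.

Step 12
Reactants: 23 3,5,7,3′,4′-penta-O-benzyl-(−)-epicatechin
Product: 24 8-bromo-3,5,7,3′,4′-penta-O-benzyl-(−)-epicatechin
Conditions: NBS, CH2Cl2, −78 °C → rt
Reagents that add atoms: N-bromosuccinimide BrN1C(=O)CCC1=O
Why: Electrophilic aromatic bromination should occur at C8, the most nucleophilic position of a 5,7-dialkoxyflavan.

Step 13
Reactants: 24 8-bromo-3,5,7,3′,4′-penta-O-benzyl-(−)-epicatechin; 20 upper–middle open-chain ketone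
Product: 27 (1RS,2S,3R)-2-(benzyloxy)-1-{4-(benzyloxy)-3-[(2R,3R,4R)-3,7-bis(benzyloxy)-2-[3,4,5-tris(benzyloxy)phenyl]chroman-4-yl]-2-fluorophenyl}-1-[3,5,7,3′,4′-penta-O-benzylepicatechin-8-yl]-3-[3,4,5-tris(benzyloxy)phenyl]propane-1,3-diol, via aryllithium 25 (not isolated), via arylcerium dichloride 26 (not isolated)
Conditions: 24, t-BuLi, THF, −78 °C; CeCl3, −78 °C; then 20 (0.4 equiv), −78 → −40 °C; aq NH4Cl
Reagents that add atoms: none
Why: Organocerium 1,2-addition, in which the weakly basic aryl cerium reagent should add to the enolisable α-alkoxy ketone instead of removing C3–H (one equivalent is consumed by the hydroxyl), the new tertiary C4 centre forming as an epimer mixture that converges in step 15.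

Step 14
Reactants: 27 open-chain tertiary carbinol holding all three units
Product: 28 ring-closed tertiary alcohol (pentadeca-O-benzyl ether of the target with a hydroxyl at C4 of the middle unit)
Conditions: KOt-Bu, 18-crown-6, THF, 65 °C
Reagents that add atoms: none
Why: KOt-Bu with 18-crown-6 turns both hydroxyls into naked alkoxides, and the C2 alkoxide attacks C8a ipso to fluorine from above the ring plane, fluoride leaving through a Meisenheimer-type or concerted transition state. The closest known reaction type is the alkoxide displacement of unactivated aryl fluorides that closes the pyran ring of chromans and flavan-3-ols, rehearsed on the upper unit in step 7. Ring C of the middle unit closes in a 6-exo mode (O1 onto sp2 C8a, leaving group outside the ring). No stereocentre is formed, and C2 and C3 keep their configuration because no bond at either centre is broken and no acidic C–H is present, so the syn relationship becomes 2,3-cis. The step needs chemoselectivity among nucleophiles and sites: O3 is benzylated, the tertiary C4 alkoxide could only close a four-membered ring, and C8a–F is the only carbon–fluorine bond in the molecule. The two flanking substituents on C8 and C4a lie in the ring plane and should not block attack perpendicular to it.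

Step 15
Reactants: 28 ring-closed tertiary alcohol
Product: 29 pentadeca-O-benzyl ether of the target (upper unit 2R,3R,4R; middle unit 2R,3R,4S; lower unit 2R,3R)
Conditions: Bu3SnH, CF3CO2H, CH2Cl2, 0 °C
Reagents that add atoms: none
Why: Ionic hydrogenation, in which acid ionises the doubly benzylic tertiary alcohol and the stannane delivers hydride to the planar C4 cation from the face anti to the C3 benzyloxy and C2 aryl groups, should give the 2,3-cis-3,4-cis (4S) middle unit from both C4 epimers.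

Step 16
Reactants: 29 pentadeca-O-benzyl ether of the target
Product: 30 CNP0115797.2, epirobinetinidol-(4β→8)-epirobinetinidol-(4α→8)-epicatechin
Conditions: H2 (1 atm), Pd(OH)2/C, THF/MeOH, rt
Reagents that add atoms: none
Why: Catalytic hydrogenolysis should cleave all fifteen benzyl ethers while the diarylmethine C4 centres and the benzylic ether bonds of the three pyran rings survive, as is usual in the final deprotection of benzylated proanthocyanidins.

Compound list
1 | (S)-4-benzyl-1,3-oxazolidin-2-one | O=C1N[C@@H](Cc2ccccc2)CO1 | starting material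
2 | (benzyloxy)acetyl chloride | ClC(=O)COCc1ccccc1 | starting material
3 | (S)-4-benzyl-3-[(benzyloxy)acetyl]-1,3-oxazolidin-2-one | O=C(COCc1ccccc1)N1[C@@H](Cc2ccccc2)COC1=O | intermediate
4 | 3,4,5-tris(benzyloxy)benzaldehyde | O=Cc1cc(OCc2ccccc2)c(OCc2ccccc2)c(OCc2ccccc2)c1 | starting material
5 | dibutylboron Z-enolate of 3 (not isolated) | CCCCB(CCCC)O/C(=C\OCc1ccccc1)N1[C@@H](Cc2ccccc2)COC1=O | intermediate
6 | (4S)-4-benzyl-3-[(2S,3R)-2-(benzyloxy)-3-hydroxy-3-[3,4,5-tris(benzyloxy)phenyl]propanoyl]-1,3-oxazolidin-2-one | O=C([C@@H](OCc1ccccc1)[C@H](O)c1cc(OCc2ccccc2)c(OCc2ccccc2)c(OCc2ccccc2)c1)N1[C@@H](Cc2ccccc2)COC1=O | intermediate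
7 | (2S,3R)-2-(benzyloxy)-3-hydroxy-N-methoxy-N-methyl-3-[3,4,5-tris(benzyloxy)phenyl]propanamide | CON(C)C(=O)[C@@H](OCc1ccccc1)[C@H](O)c1cc(OCc2ccccc2)c(OCc2ccccc2)c(OCc2ccccc2)c1 | intermediate
8 | 4-bromo-3-fluorophenol | Oc1ccc(Br)c(F)c1 | starting material
9 | 4-(benzyloxy)-1-bromo-2-fluorobenzene | Fc1cc(OCc2ccccc2)ccc1Br | intermediate
10 | [4-(benzyloxy)-2-fluorophenyl]lithium (not isolated) | [Li]c1ccc(OCc2ccccc2)cc1F | intermediate
11 | (2S,3R)-2-(benzyloxy)-1-[4-(benzyloxy)-2-fluorophenyl]-3-hydroxy-3-[3,4,5-tris(benzyloxy)phenyl]propan-1-one | O=C(c1ccc(OCc2ccccc2)cc1F)[C@@H](OCc1ccccc1)[C@H](O)c1cc(OCc2ccccc2)c(OCc2ccccc2)c(OCc2ccccc2)c1 | intermediate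
12 | (1RS,2S,3R)-2-(benzyloxy)-1-[4-(benzyloxy)-2-fluorophenyl]-3-[3,4,5-tris(benzyloxy)phenyl]propane-1,3-diol | OC(c1ccc(OCc2ccccc2)cc1F)[C@@H](OCc1ccccc1)[C@H](O)c1cc(OCc2ccccc2)c(OCc2ccccc2)c(OCc2ccccc2)c1 | intermediate
13 | potassium 4-alkoxide of 2,3-cis-(2R)-3,7-bis(benzyloxy)-2-[3,4,5-tris(benzyloxy)phenyl]chroman-4-ol, C4 epimers (not isolated) | c1ccccc1COc1ccc2c(c1)O[C@H](c1cc(OCc3ccccc3)c(OCc3ccccc3)c(OCc3ccccc3)c1)[C@H](OCc1ccccc1)C2[O-].[K+] | intermediate
14 | (2R,3S,4RS)-3,7-bis(benzyloxy)-2-[3,4,5-tris(benzyloxy)phenyl]chroman-4-yl acetate, 2,3-cis | c1ccccc1COc1ccc2c(c1)O[C@H](c1cc(OCc3ccccc3)c(OCc3ccccc3)c(OCc3ccccc3)c1)[C@H](OCc1ccccc1)C2OC(C)=O | intermediate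
15 | (2R,3S,4RS)-3,7-bis(benzyloxy)-4-bromo-2-[3,4,5-tris(benzyloxy)phenyl]chromane, 2,3-cis (not isolated) | c1ccccc1COc1ccc2c(c1)O[C@H](c1cc(OCc3ccccc3)c(OCc3ccccc3)c(OCc3ccccc3)c1)[C@H](OCc1ccccc1)C2Br | intermediate
16 | [6-(benzyloxy)-3-bromo-2-fluorophenyl]lithium (not isolated) | [Li]c1c(F)c(Br)ccc1OCc1ccccc1 | intermediate
17 | [6-(benzyloxy)-3-bromo-2-fluorophenyl]zinc bromide (not isolated) | Br[Zn]c1c(F)c(Br)ccc1OCc1ccccc1 | intermediate
18 | (2R,3R,4R)-3,7-bis(benzyloxy)-4-[6-(benzyloxy)-3-bromo-2-fluorophenyl]-2-[3,4,5-tris(benzyloxy)phenyl]chromane, 2,3-cis-3,4-trans | c1ccccc1COc1ccc2c(c1)O[C@H](c1cc(OCc3ccccc3)c(OCc3ccccc3)c(OCc3ccccc3)c1)[C@H](OCc1ccccc1)[C@H]2c1c(OCc3ccccc3)ccc(Br)c1F | intermediate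
19 | aryllithium from 18, lithium in place of bromine (not isolated) | c1ccccc1COc1ccc2c(c1)O[C@H](c1cc(OCc3ccccc3)c(OCc3ccccc3)c(OCc3ccccc3)c1)[C@H](OCc1ccccc1)[C@H]2c1c(OCc3ccccc3)ccc([Li])c1F | intermediate
20 | (2S,3R)-2-(benzyloxy)-1-{4-(benzyloxy)-3-[(2R,3R,4R)-3,7-bis(benzyloxy)-2-[3,4,5-tris(benzyloxy)phenyl]chroman-4-yl]-2-fluorophenyl}-3-hydroxy-3-[3,4,5-tris(benzyloxy)phenyl]propan-1-one | c1ccccc1COc1ccc2c(c1)O[C@H](c1cc(OCc3ccccc3)c(OCc3ccccc3)c(OCc3ccccc3)c1)[C@H](OCc1ccccc1)[C@H]2c1c(OCc3ccccc3)ccc(c1F)C(=O)[C@@H](OCc1ccccc1)[C@H](O)c1cc(OCc3ccccc3)c(OCc3ccccc3)c(OCc3ccccc3)c1 | intermediate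
21 | (−)-epicatechin, (2R,3R)-2-(3,4-dihydroxyphenyl)chromane-3,5,7-triol | Oc1cc(O)c2c(c1)O[C@H](c1ccc(O)c(O)c1)[C@H](O)C2 | starting material
22 | 5,7,3′,4′-tetra-O-benzyl-(−)-epicatechin | c1ccccc1COc1cc(OCc3ccccc3)c2c(c1)O[C@H](c1ccc(OCc3ccccc3)c(OCc3ccccc3)c1)[C@H](O)C2 | intermediate
23 | 3,5,7,3′,4′-penta-O-benzyl-(−)-epicatechin | c1ccccc1COc1cc(OCc3ccccc3)c2c(c1)O[C@H](c1ccc(OCc3ccccc3)c(OCc3ccccc3)c1)[C@H](OCc1ccccc1)C2 | intermediate
24 | 8-bromo-3,5,7,3′,4′-penta-O-benzyl-(−)-epicatechin | Brc1c(OCc3ccccc3)cc(OCc3ccccc3)c2c1O[C@H](c1ccc(OCc3ccccc3)c(OCc3ccccc3)c1)[C@H](OCc1ccccc1)C2 | intermediate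
25 | 8-lithio-3,5,7,3′,4′-penta-O-benzyl-(−)-epicatechin (not isolated) | [Li]c1c(OCc3ccccc3)cc(OCc3ccccc3)c2c1O[C@H](c1ccc(OCc3ccccc3)c(OCc3ccccc3)c1)[C@H](OCc1ccccc1)C2 | intermediate
26 | [3,5,7,3′,4′-penta-O-benzylepicatechin-8-yl]cerium dichloride (not isolated) | Cl[Ce](Cl)c1c(OCc3ccccc3)cc(OCc3ccccc3)c2c1O[C@H](c1ccc(OCc3ccccc3)c(OCc3ccccc3)c1)[C@H](OCc1ccccc1)C2 | intermediate
27 | (1RS,2S,3R)-2-(benzyloxy)-1-{4-(benzyloxy)-3-[(2R,3R,4R)-3,7-bis(benzyloxy)-2-[3,4,5-tris(benzyloxy)phenyl]chroman-4-yl]-2-fluorophenyl}-1-[3,5,7,3′,4′-penta-O-benzylepicatechin-8-yl]-3-[3,4,5-tris(benzyloxy)phenyl]propane-1,3-diol | c1ccccc1COc1ccc2c(c1)O[C@H](c1cc(OCc3ccccc3)c(OCc3ccccc3)c(OCc3ccccc3)c1)[C@H](OCc1ccccc1)[C@H]2c1c(OCc3ccccc3)ccc(c1F)C(O)(c1c(OCc3ccccc3)cc(OCc3ccccc3)c2c1O[C@H](c1ccc(OCc3ccccc3)c(OCc3ccccc3)c1)[C@H](OCc1ccccc1)C2)[C@@H](OCc1ccccc1)[C@H](O)c1cc(OCc3ccccc3)c(OCc3ccccc3)c(OCc3ccccc3)c1 | intermediate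
28 | ring-closed tertiary alcohol: pentadeca-O-benzyl ether of the target with a hydroxyl at C4 of the middle unit (middle unit 2,3-cis, C4 epimers; upper unit 2R,3R,4R; lower unit 2R,3R) | c1ccccc1COc1ccc2c(c1)O[C@H](c1cc(OCc3ccccc3)c(OCc3ccccc3)c(OCc3ccccc3)c1)[C@H](OCc1ccccc1)[C@H]2c1c(OCc3ccccc3)ccc2c1O[C@H](c1cc(OCc3ccccc3)c(OCc3ccccc3)c(OCc3ccccc3)c1)[C@H](OCc1ccccc1)C2(O)c1c(OCc3ccccc3)cc(OCc3ccccc3)c2c1O[C@H](c1ccc(OCc3ccccc3)c(OCc3ccccc3)c1)[C@H](OCc1ccccc1)C2 | intermediate
29 | pentadeca-O-benzyl ether of the target (upper unit 2R,3R,4R; middle unit 2R,3R,4S; lower unit 2R,3R) | c1ccccc1COc1ccc2c(c1)O[C@H](c1cc(OCc3ccccc3)c(OCc3ccccc3)c(OCc3ccccc3)c1)[C@H](OCc1ccccc1)[C@H]2c1c(OCc3ccccc3)ccc2c1O[C@H](c1cc(OCc3ccccc3)c(OCc3ccccc3)c(OCc3ccccc3)c1)[C@H](OCc1ccccc1)[C@@H]2c1c(OCc3ccccc3)cc(OCc3ccccc3)c2c1O[C@H](c1ccc(OCc3ccccc3)c(OCc3ccccc3)c1)[C@H](OCc1ccccc1)C2 | intermediate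
30 | CNP0115797.2, epirobinetinidol-(4β→8)-epirobinetinidol-(4α→8)-epicatechin (upper unit 2R,3R,4R; middle unit 2R,3R,4S; lower unit 2R,3R) | Oc1ccc2c(c1)O[C@H](c1cc(O)c(O)c(O)c1)[C@H](O)[C@H]2c1c(O)ccc2c1O[C@H](c1cc(O)c(O)c(O)c1)[C@H](O)[C@@H]2c1c(O)cc(O)c2c1O[C@H](c1ccc(O)c(O)c1)[C@H](O)C2 | target

Total step count: 16. Longest linear sequence: 12 steps (steps 1, 2, 3, 5, 6, 7, 8, 9, 13, 14, 15, 16).

Steps most likely to fail

Step 8. The ionised C4 centre may lose the C3 proton to give a flav-3-ene, or alkylate the benzyloxy-substituted ring A of a second molecule, faster than it captures the doubly ortho-substituted arylzinc; aryl delivery may also be poorly face-selective. The fallback sets out from 9 and 14 and comes back at 18. Aryllithium 16 (from 9) is quenched with B(OMe)3 and then KHF2 to give potassium [6-(benzyloxy)-3-bromo-2-fluorophenyl]trifluoroborate F1. F1 and acetate 14 are then treated with BF3·OEt2 in CH2Cl2 at −40 °C. The derived aryldifluoroborane transfers its aryl group from boron to the C4 cation, the known Lewis acid promoted addition of organotrifluoroborates to oxocarbenium and benzhydryl cations. This avoids the labile bromide and the basic organozinc and should again give the 3,4-trans product 18.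

Step 14. Displacement at a fluoride that is flanked by two branched carbon substituents and sits next to a tertiary alkoxide may be too slow, so that base-induced decomposition takes over. The fallback sets out from 20 and comes back at 28; it closes the ring before the lower unit is attached. NaBH4 reduces 20 to the open-chain diol F2. KOt-Bu with 18-crown-6 closes ring C at this less crowded secondary carbinol stage to the flavan-4-ol F3. Dess–Martin periodinane oxidises F3 to the flavan-4-one F4. Aryllithium 25 then adds to this cyclic ketone at −78 °C, a well-precedented addition for 4α-linked flavan dimers, to give 28.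

Step 13. Proton transfer may win over addition: deprotonation of the hydroxyl followed by retro-aldol cleavage, or enolisation at C3 with loss of configuration. The fallback sets out from 20 and comes back at 27; it removes the acidic hydroxyl from the substrate. Et3SiOTf and 2,6-lutidine convert 20 into the triethylsilyl ether F5. One equivalent of aryllithium 25 adds to F5 at −78 °C without any alkoxide next to the ketone, giving the silylated tertiary carbinol F6. Bu4NF then frees the hydroxyl to give 27.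

Further compounds
F1 | step 8 | potassium [6-(benzyloxy)-3-bromo-2-fluorophenyl]trifluoroborate | [K+].F[B-](F)(F)c1c(F)c(Br)ccc1OCc1ccccc1
F2 | step 14 | open-chain diol from reduction of 20 (C4 epimers) | c1ccccc1COc1ccc2c(c1)O[C@H](c1cc(OCc3ccccc3)c(OCc3ccccc3)c(OCc3ccccc3)c1)[C@H](OCc1ccccc1)[C@H]2c1c(OCc3ccccc3)ccc(c1F)C(O)[C@@H](OCc1ccccc1)[C@H](O)c1cc(OCc3ccccc3)c(OCc3ccccc3)c(OCc3ccccc3)c1
F3 | step 14 | flavan-4-ol of the middle unit carrying the upper unit at C8 (2,3-cis, C4 epimers) | c1ccccc1COc1ccc2c(c1)O[C@H](c1cc(OCc3ccccc3)c(OCc3ccccc3)c(OCc3ccccc3)c1)[C@H](OCc1ccccc1)[C@H]2c1c(OCc3ccccc3)ccc2c1O[C@H](c1cc(OCc3ccccc3)c(OCc3ccccc3)c(OCc3ccccc3)c1)[C@H](OCc1ccccc1)C2O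
F4 | step 14 | flavan-4-one of the middle unit carrying the upper unit at C8 (2,3-cis) | c1ccccc1COc1ccc2c(c1)O[C@H](c1cc(OCc3ccccc3)c(OCc3ccccc3)c(OCc3ccccc3)c1)[C@H](OCc1ccccc1)[C@H]2c1c(OCc3ccccc3)ccc2c1O[C@H](c1cc(OCc3ccccc3)c(OCc3ccccc3)c(OCc3ccccc3)c1)[C@H](OCc1ccccc1)C2=O
F5 | step 13 | triethylsilyl ether of 20 | c1ccccc1COc1ccc2c(c1)O[C@H](c1cc(OCc3ccccc3)c(OCc3ccccc3)c(OCc3ccccc3)c1)[C@H](OCc1ccccc1)[C@H]2c1c(OCc3ccccc3)ccc(c1F)C(=O)[C@@H](OCc1ccccc1)[C@H](O[Si](CC)(CC)CC)c1cc(OCc3ccccc3)c(OCc3ccccc3)c(OCc3ccccc3)c1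
F6 | step 13 | silylated tertiary carbinol (triethylsilyl ether of 27 at O on C2) | c1ccccc1COc1ccc2c(c1)O[C@H](c1cc(OCc3ccccc3)c(OCc3ccccc3)c(OCc3ccccc3)c1)[C@H](OCc1ccccc1)[C@H]2c1c(OCc3ccccc3)ccc(c1F)C(O)(c1c(OCc3ccccc3)cc(OCc3ccccc3)c2c1O[C@H](c1ccc(OCc3ccccc3)c(OCc3ccccc3)c1)[C@H](OCc1ccccc1)C2)[C@@H](OCc1ccccc1)[C@H](O[Si](CC)(CC)CC)c1cc(OCc3ccccc3)c(OCc3ccccc3)c(OCc3ccccc3)c1
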